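The route rests on cutting the CH2–CH2 bond at the centre of the 1,5-diene C(CH3)=CH–CH2–CH2–C(CO2H)=CH inside the 14-membered aryl ether ring. Both carbons are allylic: the one beside the Z-trisubstituted olefin can carry a removable phenylsulfonyl group and act as an allyl anion, the other is the free methylene of a 2-substituted acrylate. The key step, an intramolecular SN2′ attack (Michael addition, then loss of acetate) of the sulfonyl carbanion on a Morita–Baylis–Hillman acetate, forms this bond, closes the macrocycle and creates the (E)-enoate in one operation. Its precursor is an open-chain aryl ether assembled from (R)-6,7-epoxyneryl phenyl sulfone and a phenol derived from homogentisic acid lactone.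

Key step: step 10

Assumptions: nerol, sodium benzenesulfinate, 5-hydroxybenzofuran-2(3H)-one (homogentisic acid γ-lactone), N,O-dimethylhydroxylamine hydrochloride, methyl acrylate and the D-fructose-derived Shi ketone are taken as commercial. The two centres created without control (the Morita–Baylis–Hillman carbinol carbon in 13 and 14, the sulfonyl carbon in 17) are carried as mixtures, because both are erased before the target.

Step 1
Reactants: 1 nerol, (2Z)-3,7-dimethylocta-2,6-dien-1-ol
Product: 2 neryl bromide, (2Z)-1-bromo-3,7-dimethylocta-2,6-diene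
Conditions: PBr3 (0.4 equiv), Et2O, −10 °C, dark; used crude
Reagents that add atoms: phosphorus tribromide, BrP(Br)Br
Why: Conversion of a primary allylic alcohol into the bromide through its phosphite ester (SN2 by bromide), which at low temperature should keep the Z olefin and avoid allylic transposition.

Step 2
Reactants: 2 neryl bromide; 3 sodium benzenesulfinate
Product: 4 neryl phenyl sulfone, {[(2Z)-3,7-dimethylocta-2,6-dien-1-yl]sulfonyl}benzene
Conditions: DMF, 0 °C → rt
Reagents that add atoms: none
Why: S-alkylation of the sulfinate anion by a primary allylic bromide (SN2), which should leave the olefin geometry untouched.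

Step 3
Reactants: 4 neryl phenyl sulfone
Product: 5 (R)-6,7-epoxyneryl phenyl sulfone, (3R)-2,2-dimethyl-3-[(3Z)-3-methyl-5-(phenylsulfonyl)pent-3-en-1-yl]oxirane
Conditions: D-fructose-derived Shi ketone (0.3 equiv), Oxone (2KHSO5·KHSO4·K2SO4), K2CO3, Bu4NHSO4 (cat.), MeCN/CH2(OMe)2/aq. Na2B4O7 buffer, 0 °C
Reagents that add atoms: potassium peroxymonosulfate (active part of Oxone), [K+].[O-]S(=O)(=O)OO
Why: Shi asymmetric epoxidation, in which the chiral dioxirane should transfer oxygen through a spiro transition state to the electron-rich distal olefin (the other olefin is deactivated by the allylic sulfonyl group) on the face that gives the R epoxide.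

Step 4
Reactants: 6 5-hydroxybenzofuran-2(3H)-one (homogentisic acid γ-lactone)
Product: 7 5-(tert-butyldimethylsilyloxy)benzofuran-2(3H)-one
Conditions: TBSCl, imidazole, CH2Cl2, 0 °C → rt
Reagents that add atoms: tert-butyldimethylsilyl chloride, CC(C)(C)[Si](C)(C)Cl
Why: Silylation of the only free phenol, while the lactone keeps the second hydroquinone oxygen masked and so tells the two apart.

Step 5
Reactants: 7 silylated lactone; 8 N,O-dimethylhydroxylamine hydrochloride
Product: 9 2-[5-(tert-butyldimethylsilyloxy)-2-hydroxyphenyl]-N-methoxy-N-methylacetamide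
Conditions: 8 (2 equiv), AlMe3 (2 equiv), CH2Cl2, 0 °C → rt; aq. KNaC4H4O6 (potassium sodium tartrate)
Reagents that add atoms: none
Why: Weinreb aminolysis of an activated aryl lactone by the aluminium amide formed in the flask, which frees the ring phenol and turns the acyl carbon into a latent aldehyde.

Step 6
Reactants: 5 (R)-epoxide; 9 phenol
Product: 10 2-[5-(tert-butyldimethylsilyloxy)-2-{[(3R,6Z)-3-hydroxy-2,6-dimethyl-8-(phenylsulfonyl)oct-6-en-2-yl]oxy}phenyl]-N-methoxy-N-methylacetamide
Conditions: 9 (2 equiv), BF3·OEt2 (0.3 equiv), 4 Å molecular sieves, CH2Cl2, −40 → −20 °C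
Reagents that add atoms: none
Why: Lewis acid-catalysed, SN1-like opening of a trisubstituted epoxide by an oxygen nucleophile at the tertiary carbon, so the phenol should bond to CMe2 while the secondary C–O bond and its R configuration stay untouched.

Step 7
Reactants: 10 Weinreb amide
Product: 11 2-[5-(tert-butyldimethylsilyloxy)-2-{[(3R,6Z)-3-hydroxy-2,6-dimethyl-8-(phenylsulfonyl)oct-6-en-2-yl]oxy}phenyl]acetaldehyde
Conditions: i-Bu2AlH (2.5 equiv), THF, −78 °C; aq. KNaC4H4O6
Reagents that add atoms: none
Why: Partial reduction of a Weinreb amide, whose aluminium chelate should collapse to the aldehyde only on work-up, with sulfone, silyl ether and olefin inert at −78 °C.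

Step 8
Reactants: 11 arylacetaldehyde; 12 methyl acrylate
Product: 13 methyl 3-hydroxy-2-methylidene-4-[aryl]butanoate, aryl as in 11 (both epimers at the new carbinol carbon)
Conditions: methyl acrylate (neat, excess), DABCO (1 equiv), rt, dark
Reagents that add atoms: none
Why: Morita–Baylis–Hillman reaction (amine-derived zwitterionic enolate, aldol addition, elimination of the amine); the new carbinol centre is not controlled and disappears in step 10.

Step 9
Reactants: 13 Morita–Baylis–Hillman alcohol
Product: 14 diacetate of 13 (allylic acetate and acetate of the R carbinol)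
Conditions: Ac2O, pyridine, DMAP (cat.), CH2Cl2, 0 °C → rt
Reagents that add atoms: acetic anhydride, CC(=O)OC(C)=O
Why: DMAP-catalysed acylation of both secondary alcohols, which should make the allylic oxygen a leaving group and protect the R carbinol in the same operation.

Step 10
Reactants: 14 diacetate
Product: 17 macrocyclic allylic sulfone (14-membered ring; methyl ester; acetate; aryl silyl ether; phenylsulfonyl on the ring carbon beside the Z olefin; both epimers there), via lithiated allyl sulfone 15 (not isolated), via macrocyclic lithium ester enolate 16 (not isolated)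
Conditions: LiN(SiMe3)2 (1.05 equiv, added over 2 h), THF (1 mM), −78 → 0 °C; aq. NH4Cl
Reagents that add atoms: none
Why: LiN(SiMe3)2 should remove the most acidic proton (allylic and α to sulfonyl) to give carbanion 15, whose α-carbon adds to the unsubstituted methylene terminus of the 2-substituted acrylate to give ester enolate 16, and E1cB loss of the allylic acetate then delivers the trisubstituted enoate (overall SN2′). The closest known reactions are SN2′ alkylations of stabilised carbanions by Morita–Baylis–Hillman acetates and the sulfone-anion macrocyclisations used for 14-membered terpenoid rings. The single ring closes in a 14-endo-trig mode, favoured over oligomerisation by working at about 1 mM and by the arene and two olefins that limit the conformations of the chain. The new stereocentre at the sulfonyl carbon is not controlled and is erased in step 11, while the (E)-enoate geometry (CO2Me trans to CH2Ar) should be set by allylic 1,3-strain in the elimination from 16, as in open-chain cases. The step needs α- over γ-attack of the allyl anion (the γ-carbon is fully substituted), retention of the Z olefin (the sulfonyl-stabilised anion keeps its geometry at low temperature) and conjugate addition in preference to attack on the two acetates (soft carbanion against hard ester carbonyls).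

Step 11
Reactants: 17 macrocyclic allylic sulfone
Product: 18 protected target (methyl ester, acetate of the R carbinol, aryl tert-butyldimethylsilyl ether)
Conditions: PdCl2(dppp) (10 mol%; dppp = Ph2P(CH2)3PPh2), NaBH4 (5 equiv), THF/i-PrOH 4:1, 0 °C → rt
Reagents that add atoms: none
Why: Palladium-catalysed hydride desulfonylation of an allylic sulfone, in which zerovalent palladium ionises the allylic C–S bond to a π-allyl complex and hydride should go to the less substituted terminus (the former sulfonyl carbon), keeping position and Z geometry of the trisubstituted olefin while NaBH4 spares the ester and acetate.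

Step 12
Reactants: 18 protected target
Product: 19 target
Conditions: LiOH·H2O (10 equiv), degassed THF/MeOH/H2O 3:1:1, 50 °C; then 1 M HCl to pH 4, 0 °C
Reagents that add atoms: water (delivered as hydroxide from LiOH), O
Why: Saponification of the methyl enoate and the acetate together with hydroxide cleavage of the aryl silyl ether in one operation, with no stereocentre or olefin involved.

Compound list
1 | nerol, (2Z)-3,7-dimethylocta-2,6-dien-1-ol | CC(C)=CCC/C(C)=C\CO | starting material
2 | neryl bromide | CC(C)=CCC/C(C)=C\CBr | intermediate
3 | sodium benzenesulfinate | [Na+].[O-]S(=O)c1ccccc1 | starting material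
4 | neryl phenyl sulfone | CC(C)=CCC/C(C)=C\CS(=O)(=O)c1ccccc1 | intermediate
5 | (R)-6,7-epoxyneryl phenyl sulfone | CC1(C)O[C@@H]1CC/C(C)=C\CS(=O)(=O)c1ccccc1 | intermediate
6 | 5-hydroxybenzofuran-2(3H)-one | O=C1Cc2cc(O)ccc2O1 | starting material
7 | 5-(tert-butyldimethylsilyloxy)benzofuran-2(3H)-one | O=C1Cc2cc(O[Si](C)(C)C(C)(C)C)ccc2O1 | intermediate
8 | N,O-dimethylhydroxylamine hydrochloride | CNOC.Cl | starting material
9 | 2-[5-(tert-butyldimethylsilyloxy)-2-hydroxyphenyl]-N-methoxy-N-methylacetamide | CON(C)C(=O)Cc1cc(O[Si](C)(C)C(C)(C)C)ccc1O | intermediate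
10 | tertiary aryl ether with (3R)-carbinol, (6Z)-olefin, Weinreb amide | CON(C)C(=O)Cc1cc(O[Si](C)(C)C(C)(C)C)ccc1OC(C)(C)[C@H](O)CC/C(C)=C\CS(=O)(=O)c1ccccc1 | intermediate
11 | arylacetaldehyde from 10 | O=CCc1cc(O[Si](C)(C)C(C)(C)C)ccc1OC(C)(C)[C@H](O)CC/C(C)=C\CS(=O)(=O)c1ccccc1 | intermediate
12 | methyl acrylate | C=CC(=O)OC | starting material
13 | Morita–Baylis–Hillman alcohol (both epimers at the new carbinol) | C=C(C(=O)OC)C(O)Cc1cc(O[Si](C)(C)C(C)(C)C)ccc1OC(C)(C)[C@H](O)CC/C(C)=C\CS(=O)(=O)c1ccccc1 | intermediate
14 | diacetate of 13 | C=C(C(=O)OC)C(OC(C)=O)Cc1cc(O[Si](C)(C)C(C)(C)C)ccc1OC(C)(C)[C@H](OC(C)=O)CC/C(C)=C\CS(=O)(=O)c1ccccc1 | intermediate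
15 | lithiated allyl sulfone of 14 (not isolated) | [Li+].C=C(C(=O)OC)C(OC(C)=O)Cc1cc(O[Si](C)(C)C(C)(C)C)ccc1OC(C)(C)[C@H](OC(C)=O)CC/C(C)=C\[CH-]S(=O)(=O)c1ccccc1 | intermediate
16 | macrocyclic lithium ester enolate (not isolated) | [Li+].C/C1=C/C(S(=O)(=O)c3ccccc3)CC(=C([O-])OC)C(OC(C)=O)Cc2cc(O[Si](C)(C)C(C)(C)C)ccc2OC(C)(C)[C@H](OC(C)=O)CC1 | intermediate
17 | macrocyclic allylic sulfone (both epimers at the sulfonyl carbon) | C/C1=C/C(S(=O)(=O)c3ccccc3)C/C(C(=O)OC)=C\Cc2cc(O[Si](C)(C)C(C)(C)C)ccc2OC(C)(C)[C@H](OC(C)=O)CC1 | intermediate
18 | protected target (methyl ester, acetate, aryl silyl ether) | C/C1=C/CC/C(C(=O)OC)=C\Cc2cc(O[Si](C)(C)C(C)(C)C)ccc2OC(C)(C)[C@H](OC(C)=O)CC1 | intermediate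
19 | target | C/C1=C/CC/C(C(=O)O)=C\Cc2cc(O)ccc2OC(C)(C)[C@H](O)CC1 | target

Total step count: 12. Longest linear sequence: 10 steps (1, 2, 3, 6, 7, 8, 9, 10, 11, 12, from nerol).

Steps most likely to fail

Step 6. The activated epoxide may alkylate the electron-rich arene at carbon, or rearrange to a ketone by hydride shift before the weakly nucleophilic phenol arrives, and the amide may tie up the Lewis acid. The fallback sets out from sulfone 4 and phenol 9 and returns at 10. Epoxidation of the distal olefin of 4 with mCPBA (CH2Cl2, 0 °C) would give racemic epoxide F1. HBr (Et2O, −20 °C) would open it at the tertiary carbon to bromohydrin F2, and Dess–Martin oxidation would give α-bromo ketone F3. Alkylation of the phenoxide of 9 with F3 (K2CO3, acetone, rt), a displacement at a tertiary α-keto carbon of the kind used for aryloxyisobutyrates, would give aryloxy ketone F4. Reduction with the (S)-Me-CBS oxazaborolidine and catecholborane (toluene, −78 °C), with the quaternary aryloxy carbon as the large group, would set the R carbinol and give 10.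

Step 10. Intermolecular addition may outrun ring closure, or the elimination inside the ring may erode the enoate geometry. The fallback sets out from diacetate 14 and returns at 17. DABCO (THF, rt) would move the allylic acetate to the primary carbon by two successive SN2′ steps and give (E)-2-(acetoxymethyl)enoate F5, in which the enoate geometry is fixed before the ring is closed. The sodium salt of the sulfone (NaH, THF) would then be added slowly to Pd(PPh3)4 in THF at reflux. Ionisation of the allylic acetate by zerovalent palladium and attack of the sulfonyl carbanion on the unsubstituted terminus of the π-allyl complex (Tsuji–Trost macrocyclisation) would give 17.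

Step 11. The palladium hydride may reduce the enoate in conjugate fashion, deliver hydride to the wrong allyl terminus, or let the Z olefin isomerise through syn/anti exchange of the π-allyl complex. The fallback sets out from 17 and returns at the target 19. Saponification first (LiOH, THF/MeOH/H2O, 50 °C) would give sulfonyl hydroxy acid F6, which has no group left that LiBHEt3 reduces. PdCl2(dppp) (10 mol%) with LiBHEt3 (6 equiv) in THF at 0 °C, the variant of this desulfonylation that best retains olefin position and geometry, would then give 19 after acidification.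

Further compounds
F1 | step 6 | racemic 6,7-epoxyneryl phenyl sulfone | CC1(C)OC1CC/C(C)=C\CS(=O)(=O)c1ccccc1
F2 | step 6 | (6Z)-2-bromo-2,6-dimethyl-8-(phenylsulfonyl)oct-6-en-3-ol (racemic) | CC(C)(Br)C(O)CC/C(C)=C\CS(=O)(=O)c1ccccc1
F3 | step 6 | (6Z)-2-bromo-2,6-dimethyl-8-(phenylsulfonyl)oct-6-en-3-one | CC(C)(Br)C(=O)CC/C(C)=C\CS(=O)(=O)c1ccccc1
F4 | step 6 | aryloxy ketone (3-oxo analogue of 10) | CON(C)C(=O)Cc1cc(O[Si](C)(C)C(C)(C)C)ccc1OC(C)(C)C(=O)CC/C(C)=C\CS(=O)(=O)c1ccccc1
F5 | step 10 | (E)-2-(acetoxymethyl)enoate isomer of 14 | COC(=O)/C(COC(C)=O)=C/Cc1cc(O[Si](C)(C)C(C)(C)C)ccc1OC(C)(C)[C@H](OC(C)=O)CC/C(C)=C\CS(=O)(=O)c1ccccc1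
F6 | step 11 | macrocyclic sulfonyl hydroxy acid (both epimers at the sulfonyl carbon) | C/C1=C/C(S(=O)(=O)c3ccccc3)C/C(C(=O)O)=C\Cc2cc(O)ccc2OC(C)(C)[C@H](O)CC1
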